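**Plan**

- Cuts: the O7 acetyl; the (12Z)-diene at C13–C14 (Stille) and C12=C13 (iodo-Wittig), back to a γ-lactone that ties O8 to C12; C5–H, C6–O and C7–H back to a Δ5-7-ketone; then C5–C10 and C1–C2 together, which opens rings B and A to an acyclic (Z)-β-bromoenone with a primary bromide at C2; this is cut at C6–C7 (alkynyllithium + aldehyde), C9–C10 (isopropenyl cuprate + epoxide) and C8=C9 (Wittig).
- Forward: C7–C12 chain, epoxy alcohol, isopropenyl group (C10, C20, C1) at C9, union with the C2–C6 alkyne, lactone and bromoenone, then ring B and ring A in one nickel-mediated operation, then O7/O6/H5, side chain, acetate.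
- Enabling feature: C10 is quaternary and its neighbour C1 is a methylene. A C5-alkenylnickel that adds across a C10=C1 isopropenyl group (ring B, 6-exo) is left as a neopentyl C1–Ni bond with no β-hydrogen, which can be joined to the C2 bromide hanging from the gem-dimethyl carbon C4 (ring A). C1 and C2 are both electrophile-derived, so this is a reductive union of like polarity.
- Stereochemistry: C8 and C9 from one Sharpless epoxidation (the only catalyst-controlled event) and its invertive opening; C10 by substrate control in the key step; C7, C6 and C5 in one borane step relayed from C8 and C10; 12Z from the α-iodo ylide.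
- Helpers removed later: the C7 ketone (activates C5–Br, becomes the 7-OH), the γ-lactone (temporary ring, opened by reduction and olefination), both bromides.

Key step: step 12

Remark on the chemistry: labdane numbering (C1–C20) is used. The SMILES is read as the ent-labdane (5R,6S,7R,8R,9S,10R,12Z), in which O6, O7, O8 and C11 are all equatorial on ring B and the C8 and C10 methyl groups are syn-diaxial.

**Step 1**
Reactants: 1 3-[(tert-butyldimethylsilyl)oxy]propanal
Product: 2 ethyl (2E)-5-[(tert-butyldimethylsilyl)oxy]-2-methylpent-2-enoate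
Conditions: Ph3P=C(CH3)CO2Et, CH2Cl2, 25 °C
Reagents that add atoms: ethyl 2-(triphenylphosphoranylidene)propanoate, CCOC(=O)C(C)=P(c1ccccc1)(c1ccccc1)c1ccccc1
Why: Wittig olefination with a stabilised ylide should give the (E)-trisubstituted enoate, and this C8=C9 geometry is what the later epoxide opening turns into the C8/C9 relative configuration.

**Step 2**
Reactants: 2 ethyl (2E)-5-[(tert-butyldimethylsilyl)oxy]-2-methylpent-2-enoate
Product: 3 (2E)-5-[(tert-butyldimethylsilyl)oxy]-2-methylpent-2-en-1-ol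
Conditions: iBu2AlH (2.2 equiv), CH2Cl2, −78 °C
Reagents that add atoms: none
Why: 1,2-reduction of the enoate by iBu2AlH should give the allylic alcohol needed for the directed epoxidation without touching the silyl ether.

**Step 3**
Reactants: 3 (2E)-5-[(tert-butyldimethylsilyl)oxy]-2-methylpent-2-en-1-ol
Product: 4 [(2S,3S)-3-{2-[(tert-butyldimethylsilyl)oxy]ethyl}-2-methyloxiran-2-yl]methanol
Conditions: Ti(OiPr)4 (10 mol %), L-(+)-diethyl tartrate (12 mol %), tBuOOH, 4 Å molecular sieves, CH2Cl2, −20 °C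
Reagents that add atoms: tert-butyl hydroperoxide, CC(C)(C)OO
Why: Sharpless asymmetric epoxidation of an (E)-2-methyl allylic alcohol with L-(+)-tartrate should give the (2S,3S)-epoxide, which fixes C8 and sets C9 for inversion.

**Step 4**
Reactants: 4 [(2S,3S)-3-{2-[(tert-butyldimethylsilyl)oxy]ethyl}-2-methyloxiran-2-yl]methanol
Product: 5 (2R,3S)-3-{2-[(tert-butyldimethylsilyl)oxy]ethyl}-2,4-dimethylpent-4-ene-1,2-diol
Conditions: CH2=C(CH3)MgBr (3.5 equiv), CuI (20 mol %), THF, −30 to 0 °C; aq NH4Cl
Reagents that add atoms: isopropenylmagnesium bromide, CC(=C)[Mg]Br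
Why: copper-catalysed Grignard opening of a 2-methyl-2,3-epoxy alcohol should occur at the less substituted C9 with inversion (SN2), which sets C9 anti to O8 and leaves the tertiary carbinol C8 untouched.

**Step 5**
Reactants: 5 (2R,3S)-3-{2-[(tert-butyldimethylsilyl)oxy]ethyl}-2,4-dimethylpent-4-ene-1,2-diol
Product: 6 (2R,3S)-3-{2-[(tert-butyldimethylsilyl)oxy]ethyl}-2-hydroxy-2,4-dimethylpent-4-enal
Conditions: SO3·pyridine, DMSO, iPr2NEt, CH2Cl2, 0 °C
Reagents that add atoms: none
Why: Parikh–Doering oxidation should convert the primary alcohol to the aldehyde without glycol cleavage, and C8 cannot epimerise because it bears no hydrogen.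

**Step 6**
Reactants: 7 3,3-dimethyloxolan-2-one
Product: 8 3,3-dimethyloxolan-2-ol
Conditions: iBu2AlH (1.1 equiv), CH2Cl2, −78 °C
Reagents that add atoms: none
Why: partial reduction of a γ-lactone by iBu2AlH at low temperature should stop at the lactol, a masked 4-hydroxy-2,2-dimethylbutanal.

**Step 7**
Reactants: 8 3,3-dimethyloxolan-2-ol
Product: 9 3,3-dimethylpent-4-yn-1-ol
Conditions: (MeO)2P(O)C(N2)C(O)CH3, K2CO3, MeOH, 0 to 25 °C
Reagents that add atoms: dimethyl (1-diazo-2-oxopropyl)phosphonate, COP(=O)(OC)C(=[N+]=[N-])C(C)=O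
Why: Seyferth–Gilbert homologation in the Ohira–Bestmann variant should act on the open hydroxy aldehyde form of the lactol and add C6 as the alkyne terminus next to the gem-dimethyl carbon C4.

**Step 8**
Reactants: 9 3,3-dimethylpent-4-yn-1-ol
Product: 10 5-bromo-3,3-dimethylpent-1-yne
Conditions: CBr4, PPh3, CH2Cl2, 0 °C
Reagents that add atoms: carbon tetrabromide, BrC(Br)(Br)Br
Why: the Appel reaction should convert the unhindered primary alcohol into the C2 bromide under neutral conditions that leave the terminal alkyne alone.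

**Step 9**
Reactants: 10 5-bromo-3,3-dimethylpent-1-yne; 6 (2R,3S)-3-{2-[(tert-butyldimethylsilyl)oxy]ethyl}-2-hydroxy-2,4-dimethylpent-4-enal
Product: 12 (3S,4R)-10-bromo-3-{2-[(tert-butyldimethylsilyl)oxy]ethyl}-2,4,8,8-tetramethyldec-1-en-6-yne-4,5-diol (both epimers at the new carbinol carbon), via lithium acetylide 11 (not isolated)
Conditions: n-BuLi, 10 (2.3 equiv), THF, −78 °C; then 6, −78 to −20 °C; aq NH4Cl
Reagents that add atoms: none
Why: alkynyllithium addition to the aldehyde should form C6–C7, since deprotonation of the terminal alkyne is far faster than bromine–lithium exchange, and the new carbinol centre needs no control because it is oxidised in the next step.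

**Step 10**
Reactants: 12 (3S,4R)-10-bromo-3-{2-[(tert-butyldimethylsilyl)oxy]ethyl}-2,4,8,8-tetramethyldec-1-en-6-yne-4,5-diol
Product: 15 (4S,5R)-5-(6-bromo-4,4-dimethylhex-2-ynoyl)-5-methyl-4-(prop-1-en-2-yl)oxolan-2-one, via silyl ynone 13 (not isolated), via ynone lactol 14 (not isolated)
Conditions: CrO3, H2SO4, H2O, acetone, 0 to 25 °C
Reagents that add atoms: none
Why: Jones oxidation should first give the ynone, then the acidic medium should cleave the primary silyl ether and the freed C12 alcohol should be oxidised through the lactol on the tertiary O8 to the γ-lactone, a temporary ring that protects O8 and stores C12 at the acid level.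

**Step 11**
Reactants: 15 (4S,5R)-5-(6-bromo-4,4-dimethylhex-2-ynoyl)-5-methyl-4-(prop-1-en-2-yl)oxolan-2-one
Product: 16 (4S,5R)-5-[(2Z)-3,6-dibromo-4,4-dimethylhex-2-enoyl]-5-methyl-4-(prop-1-en-2-yl)oxolan-2-one
Conditions: LiBr, AcOH, MeCN, 40 °C
Reagents that add atoms: lithium bromide, [Li+].[Br-]
Why: conjugate hydrobromination of the ynone (anti addition of HBr) should place bromine on C5 cis to the acyl group, the (Z)-β-bromoenone geometry that ring B formation needs.

**Step 12**
Reactants: 16 (4S,5R)-5-[(2Z)-3,6-dibromo-4,4-dimethylhex-2-enoyl]-5-methyl-4-(prop-1-en-2-yl)oxolan-2-one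
Product: 18 (3aR,9aS,9bS)-3a,6,6,9a-tetramethyl-1,3a,6,7,8,9,9a,9b-octahydronaphtho[2,1-b]furan-2,4-dione, via σ-alkylnickel bromide 17 (not isolated)
Conditions: NiBr2(MeOCH2CH2OMe) (15 mol %), 4,4'-di-tert-butyl-2,2'-bipyridine (18 mol %), Mn powder (3 equiv), NaI (0.5 equiv), N,N-dimethylacetamide, 0.01 M, slow addition of 16, 30 °C
Reagents that add atoms: none
Why: Proposed new method: zerovalent nickel should add to the enone-activated alkenyl C5–Br bond, the alkenylnickel should insert the C10=C1 isopropenyl group to give the neopentyl σ-alkylnickel 17, which cannot lose a β-hydrogen because C10 is quaternary, and after reduction by Mn to monovalent nickel this species should take the bromine atom from C2–Br, recapture the C2 radical as a seven-membered dialkyl trivalent nickelacycle and form C1–C2 by reductive elimination, a union of two electrophile-derived carbons. The closest known reaction type is the nickel-catalysed reductive aryl- or alkenyl-alkylation of a tethered 1,1-disubstituted alkene with an external primary alkyl bromide (cyclisation followed by cross-electrophile coupling); the new element is that the alkyl bromide sits in the same molecule, so that a second ring closes. Ring B closes by 6-exo-trig migratory insertion and ring A closes as a six-membered ring by C(sp3)–C(sp3) reductive elimination from the nickelacycle. The only new stereocentre, C10, is set by the substrate: the trans-fused γ-lactone holds C9–C11 equatorial on the forming ring B, allylic 1,3-strain keeps C9–H eclipsed with C10=C1, and the nickel-bearing C1 should therefore take the equatorial and the methyl the axial position, syn to the C8 methyl as in the target. The step needs the alkenyl bromide to react before the alkyl bromide (secured by the β-bromoenone, the far better partner for oxidative addition), 6-exo rather than 7-endo insertion (secured by the four-atom C6–C9 tether and the 1,1-disubstituted alkene) and ring closure rather than intermolecular coupling (secured by high dilution and the gem-dimethyl group at C4).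

**Step 13**
Reactants: 18 (3aR,9aS,9bS)-3a,6,6,9a-tetramethyl-1,3a,6,7,8,9,9a,9b-octahydronaphtho[2,1-b]furan-2,4-dione
Product: 21 (3aR,4R,5S,5aR,9aR,9bS)-4,5-dihydroxy-3a,6,6,9a-tetramethyldecahydronaphtho[2,1-b]furan-2(1H)-one, via allyloxyborane 19 (not isolated), via alkylborane 20 (not isolated)
Conditions: BH3·THF (3 equiv), THF, 0 to 25 °C; then NaBO3·4H2O, H2O, 25 °C
Reagents that add atoms: sodium perborate, [Na+].[Na+].O[B-]1(O)OO[B-](O)(O)OO1
Why: borane should reduce the C7 ketone by axial attack anti to the axial C8 methyl (equatorial 7-O) and then hydroborate C5=C6 anti to that borate and opposite the axial C10 and C4 methyls, so that oxidation with retention gives the equatorial 6-OH and the trans ring fusion, the reduction–hydroboration of a cyclic enone to a trans-diequatorial diol known for steroidal 4-en-3-ones.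

**Step 14**
Reactants: 21 (3aR,4R,5S,5aR,9aR,9bS)-4,5-dihydroxy-3a,6,6,9a-tetramethyldecahydronaphtho[2,1-b]furan-2(1H)-one
Product: 22 (3aR,4R,5S,5aR,9aR,9bS)-3a,6,6,9a-tetramethyldodecahydronaphtho[2,1-b]furan-2,4,5-triol (both anomers)
Conditions: iBu2AlH (3.5 equiv), CH2Cl2, −78 °C
Reagents that add atoms: none
Why: partial reduction of the γ-lactone by iBu2AlH should stop at the lactol, the masked C12 aldehyde, while the two hydroxyls are carried as aluminium alkoxides.

**Step 15**
Reactants: 22 (3aR,4R,5S,5aR,9aR,9bS)-3a,6,6,9a-tetramethyldodecahydronaphtho[2,1-b]furan-2,4,5-triol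
Product: 23 (1S,2R,3R,4S,4aR,8aR)-4-[(2Z)-3-iodobut-2-en-1-yl]-3,4a,8,8-tetramethyldecahydronaphthalene-1,2,3-triol
Conditions: EtPPh3I, n-BuLi, THF, 25 °C; I2, −78 °C; NaN(SiMe3)2, −78 to −20 °C; then 22, −78 to −20 °C
Reagents that add atoms: ethyltriphenylphosphonium iodide, CC[P+](c1ccccc1)(c1ccccc1)c1ccccc1.[I-]; iodine, II
Why: Stork–Zhao-type olefination of the ring-opened hydroxy aldehyde with the α-iodo ylide should give the (Z)-2-iodoalkene under kinetic control, with iodine cis to C11, and should release O8.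

**Step 16**
Reactants: 23 (1S,2R,3R,4S,4aR,8aR)-4-[(2Z)-3-iodobut-2-en-1-yl]-3,4a,8,8-tetramethyldecahydronaphthalene-1,2,3-triol
Product: 24 (1S,2R,3R,4S,4aR,8aR)-3,4a,8,8-tetramethyl-4-[(2Z)-3-methylpenta-2,4-dien-1-yl]decahydronaphthalene-1,2,3-triol
Conditions: Bu3SnCH=CH2, Pd(PPh3)4 (10 mol %), CuI (20 mol %), DMF, 40 °C
Reagents that add atoms: tributyl(vinyl)stannane, C=C[Sn](CCCC)(CCCC)CCCC
Why: Stille coupling should replace iodine by vinyl with retention of the alkene geometry and give the (12Z)-diene in the presence of the free hydroxyls.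

**Step 17**
Reactants: 24 (1S,2R,3R,4S,4aR,8aR)-3,4a,8,8-tetramethyl-4-[(2Z)-3-methylpenta-2,4-dien-1-yl]decahydronaphthalene-1,2,3-triol
Product: 25 (1S,2R,3R,4S,4aR,8aR)-1,3-dihydroxy-3,4a,8,8-tetramethyl-4-[(2Z)-3-methylpenta-2,4-dien-1-yl]decahydronaphthalen-2-yl acetate (CNP0225877.2)
Conditions: Ac2O (1.1 equiv), pyridine, CH2Cl2, 0 °C
Reagents that add atoms: acetic anhydride, CC(=O)OC(C)=O
Why: acylation should occur at the equatorial C7 hydroxyl, the most accessible one, because the C8 hydroxyl is tertiary and the C6 hydroxyl is shielded by the peri-related equatorial methyl on C4.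

**Compound list**

1 | 3-[(tert-butyldimethylsilyl)oxy]propanal | CC(C)(C)[Si](C)(C)OCCC=O | starting material
2 | ethyl (2E)-5-[(tert-butyldimethylsilyl)oxy]-2-methylpent-2-enoate | CCOC(=O)/C(C)=C/CCO[Si](C)(C)C(C)(C)C | intermediate
3 | (2E)-5-[(tert-butyldimethylsilyl)oxy]-2-methylpent-2-en-1-ol | CC(C)(C)[Si](C)(C)OCC/C=C(\C)CO | intermediate
4 | [(2S,3S)-3-{2-[(tert-butyldimethylsilyl)oxy]ethyl}-2-methyloxiran-2-yl]methanol | CC(C)(C)[Si](C)(C)OCC[C@@H]1O[C@@]1(C)CO | intermediate
5 | (2R,3S)-3-{2-[(tert-butyldimethylsilyl)oxy]ethyl}-2,4-dimethylpent-4-ene-1,2-diol | CC(C)(C)[Si](C)(C)OCC[C@@H](C(C)=C)[C@@](C)(O)CO | intermediate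
6 | (2R,3S)-3-{2-[(tert-butyldimethylsilyl)oxy]ethyl}-2-hydroxy-2,4-dimethylpent-4-enal | CC(C)(C)[Si](C)(C)OCC[C@@H](C(C)=C)[C@@](C)(O)C=O | intermediate
7 | 3,3-dimethyloxolan-2-one (α,α-dimethyl-γ-butyrolactone) | CC1(C)CCOC1=O | starting material
8 | 3,3-dimethyloxolan-2-ol | CC1(C)CCOC1O | intermediate
9 | 3,3-dimethylpent-4-yn-1-ol | C#CC(C)(C)CCO | intermediate
10 | 5-bromo-3,3-dimethylpent-1-yne | C#CC(C)(C)CCBr | intermediate
11 | (5-bromo-3,3-dimethylpent-1-yn-1-yl)lithium | [Li]C#CC(C)(C)CCBr | intermediate (not isolated)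
12 | (3S,4R)-10-bromo-3-{2-[(tert-butyldimethylsilyl)oxy]ethyl}-2,4,8,8-tetramethyldec-1-en-6-yne-4,5-diol (both epimers at the propargylic carbinol) | CC(C)(C)[Si](C)(C)OCC[C@@H](C(C)=C)[C@@](C)(O)C(O)C#CC(C)(C)CCBr | intermediate
13 | (3S,4R)-10-bromo-3-{2-[(tert-butyldimethylsilyl)oxy]ethyl}-4-hydroxy-2,4,8,8-tetramethyldec-1-en-6-yn-5-one | CC(C)(C)[Si](C)(C)OCC[C@@H](C(C)=C)[C@@](C)(O)C(=O)C#CC(C)(C)CCBr | intermediate (not isolated)
14 | 6-bromo-1-[(2R,3S)-5-hydroxy-2-methyl-3-(prop-1-en-2-yl)oxolan-2-yl]-4,4-dimethylhex-2-yn-1-one (both anomers) | OC1C[C@@H](C(C)=C)[C@@](C)(O1)C(=O)C#CC(C)(C)CCBr | intermediate (not isolated)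
15 | (4S,5R)-5-(6-bromo-4,4-dimethylhex-2-ynoyl)-5-methyl-4-(prop-1-en-2-yl)oxolan-2-one | O=C1C[C@@H](C(C)=C)[C@@](C)(O1)C(=O)C#CC(C)(C)CCBr | intermediate
16 | (4S,5R)-5-[(2Z)-3,6-dibromo-4,4-dimethylhex-2-enoyl]-5-methyl-4-(prop-1-en-2-yl)oxolan-2-one | O=C1C[C@@H](C(C)=C)[C@@](C)(O1)C(=O)/C=C(Br)/C(C)(C)CCBr | intermediate
17 | ring B-closed neopentyl σ-alkylnickel bromide, nickel on C1, C2 bromide still in place (bipyridine ligand not drawn) | O=C1C[C@@H]2[C@@](C)(O1)C(=O)C=C(C(C)(C)CCBr)[C@@]2(C)C[Ni]Br | intermediate (not isolated)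
18 | (3aR,9aS,9bS)-3a,6,6,9a-tetramethyl-1,3a,6,7,8,9,9a,9b-octahydronaphtho[2,1-b]furan-2,4-dione | O=C1C[C@@H]2[C@@](C)(O1)C(=O)C=C3C(C)(C)CCC[C@]32C | intermediate
19 | allyloxyborane from reduction of the C7 ketone of 18 (drawn as the O–BH2 species) | O=C1C[C@@H]2[C@@](C)(O1)[C@H](OB)C=C3C(C)(C)CCC[C@]32C | intermediate (not isolated)
20 | alkylborane with boron on C6 and hydrogen on C5 (drawn as the BH2 species) | O=C1C[C@@H]2[C@@](C)(O1)[C@H](OB)[C@@H](B)[C@@H]3C(C)(C)CCC[C@]32C | intermediate (not isolated)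
21 | (3aR,4R,5S,5aR,9aR,9bS)-4,5-dihydroxy-3a,6,6,9a-tetramethyldecahydronaphtho[2,1-b]furan-2(1H)-one | O=C1C[C@@H]2[C@@](C)(O1)[C@H](O)[C@@H](O)[C@@H]3C(C)(C)CCC[C@]32C | intermediate
22 | (3aR,4R,5S,5aR,9aR,9bS)-3a,6,6,9a-tetramethyldodecahydronaphtho[2,1-b]furan-2,4,5-triol (both anomers) | OC1C[C@@H]2[C@@](C)(O1)[C@H](O)[C@@H](O)[C@@H]3C(C)(C)CCC[C@]32C | intermediate
23 | (1S,2R,3R,4S,4aR,8aR)-4-[(2Z)-3-iodobut-2-en-1-yl]-3,4a,8,8-tetramethyldecahydronaphthalene-1,2,3-triol | I/C(C)=C\C[C@@H]1[C@@](C)(O)[C@H](O)[C@@H](O)[C@@H]2C(C)(C)CCC[C@]21C | intermediate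
24 | (1S,2R,3R,4S,4aR,8aR)-3,4a,8,8-tetramethyl-4-[(2Z)-3-methylpenta-2,4-dien-1-yl]decahydronaphthalene-1,2,3-triol | C=C/C(C)=C\C[C@@H]1[C@@](C)(O)[C@H](O)[C@@H](O)[C@@H]2C(C)(C)CCC[C@]21C | intermediate
25 | (1S,2R,3R,4S,4aR,8aR)-1,3-dihydroxy-3,4a,8,8-tetramethyl-4-[(2Z)-3-methylpenta-2,4-dien-1-yl]decahydronaphthalen-2-yl acetate (CNP0225877.2) | C=C/C(C)=C\C[C@@H]1[C@@](C)(O)[C@H](OC(C)=O)[C@@H](O)[C@@H]2C(C)(C)CCC[C@]21C | target

Total step count: 17. Longest linear sequence: 14 steps (steps 1–5 and 9–17).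

**Steps most likely to fail**

Step 12 (proposed new method). The C2 radical may be captured by the alkenylnickel before ring B has formed (direct alkenyl–alkyl coupling), the halides may be reduced or coupled between molecules, the neopentylnickel may insert into the new enone, or the insertion may show poor facial selectivity at C10. The fallback uses known palladium and ruthenium chemistry; it sets out from 10 and 6 and comes back at 18. Elimination of HBr from 10 (KOtBu, DMSO) should give 3,3-dimethylpent-1-en-4-yne F1. Its lithium acetylide should add to 6 as in step 9 to give the propargylic diol F2. Jones oxidation as in step 10 should give the ynone lactone F3, and LiBr/AcOH the (Z)-bromoenone F4. A domino 6-exo Heck cyclisation/Suzuki coupling (Pd(OAc)2, PPh3, CH2=CHBF3K, Cs2CO3, THF/H2O) should then form C5–C10 and C1–C2 and give the ring B enone F5, which carries an allyl group on C10 and a vinyl group on C4. Ring-closing metathesis with second-generation Grubbs catalyst should close ring A at C2=C3 to give the dienone lactone F6. Hydrogenation of the disubstituted alkene over RhCl(PPh3)3 should return to 18.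

Step 15. Slow unmasking of the lactol to the hydroxy aldehyde may let the thermally labile iodo ylide decompose, and the Z selectivity may erode. The fallback builds the trisubstituted alkene as an ester; it sets out from 22 and comes back at 24, so that step 16 is not needed. Still–Gennari olefination ((CF3CH2O)2P(O)CH(CH3)CO2CH3, KN(SiMe3)2, 18-crown-6, THF, −78 °C) should give the (Z)-enoate F7. Reduction with iBu2AlH should give the (Z)-allylic alcohol F8, and MnO2 the (Z)-enal F9. Methylenation with Ph3P=CH2 should give 24.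

Step 17. Discrimination between the two secondary hydroxyls may be poor, with acetylation at O6, double acetylation or acyl migration. The fallback tells the two oxygens apart by the order in which they arise; it sets out from 18 and comes back at 25. Luche reduction (NaBH4, CeCl3·7H2O, MeOH) should give the equatorial allylic alcohol F10. Reduction with iBu2AlH should give the lactol F11, and iodo-olefination as in step 15 the vinyl iodide F12, in which O7 is the only secondary hydroxyl. Acetylation (Ac2O, 4-dimethylaminopyridine, pyridine) should give the 7-acetate F13. Epoxidation with mCPBA opposite the C10 methyl should give the 5,6-epoxide F14. Homolytic opening with (C5H5)2TiCl (trivalent titanium, from (C5H5)2TiCl2 and Mn) and 1,4-cyclohexadiene should give the tertiary C5 radical, and hydrogen atom transfer to its open face the 6-hydroxy 7-acetate F15 with trans ring fusion. Stille coupling as in step 16 should give 25.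

**Further compounds**

F1 | step 12 | 3,3-dimethylpent-1-en-4-yne | C=CC(C)(C)C#C
F2 | step 12 | (3S,4R)-3-{2-[(tert-butyldimethylsilyl)oxy]ethyl}-2,4,8,8-tetramethyldeca-1,9-dien-6-yne-4,5-diol (both carbinol epimers) | CC(C)(C)[Si](C)(C)OCC[C@@H](C(C)=C)[C@@](C)(O)C(O)C#CC(C)(C)C=C
F3 | step 12 | (4S,5R)-5-(4,4-dimethylhex-5-en-2-ynoyl)-5-methyl-4-(prop-1-en-2-yl)oxolan-2-one | O=C1C[C@@H](C(C)=C)[C@@](C)(O1)C(=O)C#CC(C)(C)C=C
F4 | step 12 | (4S,5R)-5-[(2Z)-3-bromo-4,4-dimethylhexa-2,5-dienoyl]-5-methyl-4-(prop-1-en-2-yl)oxolan-2-one | O=C1C[C@@H](C(C)=C)[C@@](C)(O1)C(=O)/C=C(Br)/C(C)(C)C=C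
F5 | step 12 | ring B enone lactone with allyl on C10 and 2-methylbut-3-en-2-yl on C5 | O=C1C[C@@H]2[C@@](C)(O1)C(=O)C=C(C(C)(C)C=C)[C@@]2(C)CC=C
F6 | step 12 | tricyclic dienone lactone, 18 with a C2=C3 double bond | O=C1C[C@@H]2[C@@](C)(O1)C(=O)C=C3C(C)(C)C=CC[C@]32C
F7 | step 15 | methyl (2Z)-2-methylbut-2-enoate attached through C4 to C9 of the 6,7,8-triol | COC(=O)/C(C)=C\C[C@@H]1[C@@](C)(O)[C@H](O)[C@@H](O)[C@@H]2C(C)(C)CCC[C@]21C
F8 | step 15 | (2Z)-allylic alcohol from F7 | OC/C(C)=C\C[C@@H]1[C@@](C)(O)[C@H](O)[C@@H](O)[C@@H]2C(C)(C)CCC[C@]21C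
F9 | step 15 | (2Z)-enal from F8 | O=C/C(C)=C\C[C@@H]1[C@@](C)(O)[C@H](O)[C@@H](O)[C@@H]2C(C)(C)CCC[C@]21C
F10 | step 17 | 7-hydroxy lactone with C5=C6, 7-OH equatorial | O=C1C[C@@H]2[C@@](C)(O1)[C@H](O)C=C3C(C)(C)CCC[C@]32C
F11 | step 17 | lactol from F10 (both anomers) | OC1C[C@@H]2[C@@](C)(O1)[C@H](O)C=C3C(C)(C)CCC[C@]32C
F12 | step 17 | (Z)-vinyl iodide 7,8-diol with C5=C6 | I/C(C)=C\C[C@@H]1[C@@](C)(O)[C@H](O)C=C2C(C)(C)CCC[C@]21C
F13 | step 17 | 7-acetate of F12 | I/C(C)=C\C[C@@H]1[C@@](C)(O)[C@H](OC(C)=O)C=C2C(C)(C)CCC[C@]21C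
F14 | step 17 | 5,6-epoxide of F13, oxygen anti to the C10 methyl | I/C(C)=C\C[C@@H]1[C@@](C)(O)[C@H](OC(C)=O)[C@H]3O[C@@]23C(C)(C)CCC[C@]21C
F15 | step 17 | (Z)-vinyl iodide 6,8-diol 7-acetate with trans ring fusion | I/C(C)=C\C[C@@H]1[C@@](C)(O)[C@H](OC(C)=O)[C@@H](O)[C@@H]2C(C)(C)CCC[C@]21C
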